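Time is the thing to reckon with here, since blue, amber and violet stand for 4.0 h, twice the span of the earlier runs.

all flasks: D 0.1 mol%; G 7.6 µM
- beta: L 7.9 mM; run made earlier
- eta: L 35 mM; run made earlier
- blue: L 10 mM; time 4.0 h
- amber: L 20 mM; time 4.0 h
- violet: L 40 mM; time 4.0 h

| run | time / min | Q / % | L / % |
|---|---|---|---|
| beta | 10.0 | 3 | 96 |
| beta | 30.0 | 12 | 87 |
| beta | 60.0 | 22 | 78 |
| beta | 80.0 | 28 | 75 |
| beta | 120 | 37 | 62 |
| eta | 10.0 | 6 | 92 |
| eta | 30.0 | 20 | 79 |
| eta | 60.0 | 31 | 63 |
| eta | 80.0 | 39 | 52 |
| eta | 120 | 55 | 38 |

(readings scatter by 2 percentage points)

1. [Q] at the end for blue, amber, violet, in this order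
2. how that number moves from the first to the last of them (falls, then rises / rises all the way / hardly changes / rises, then falls / falls all the way)

- the numbers in the tables scatter by 2 percentage points (one standard deviation)
- "hardly changes" means that all values lie within two and a half points (for a concentration: within two and a half percent of the largest)

We start from the pace of L's loss, as a fraction of the charge per hour. Over the first 30.0 min beta gives 0.260 /h and eta 0.420 /h. Eta carries 4.43 times the L and D of beta, yet its pace is 1.62 times beta's, so we take the reaction as well below first order in L and, as a working assumption, lay the later slowing on the catalyst.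

From 30.0 min to 120 min the pace is 0.167 /h in beta and 0.273 /h in eta. These centres lie 60.0 min after the early ones, so the pace would halve in 1.56 h in beta and 1.61 h in eta. Their mean, 1.59 h, a value read off scattered readings, is the fading time: the time in which the pace falls to a half.

A pace fading so makes the L used by 4.0 h 1.42 times that used by 120 min. That gives 53.9% for beta and 87.9% for eta. Interpolating in the logarithm of the charge, and stepping slightly past eta for violet, gives 59.2%, 75.1% and 90.9%.

The weak link is that L used need not be Q: at 120 min eta's balance reads 7.00% short. We put the first answer back in. If the shortfall grows with Q and with the fading catalyst, and scales with the charge, it reaches 2.01 times its reading by 4.0 h. We commit to 5.52 mM, 13.4 mM and 29.9 mM.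

The forecast, whose grounds include “This suggests Michaelis–Menten behaviour”, gives 7.2 mM, 17 mM and 36 mM, which rises all the way; its last value is higher than ours.

The flasks give 6.35 mM, 14.5 mM and 27.8 mM, which rises all the way.

    L + D → Q + D, rate k1*[L]*[D]/(1 + ([L]/Km1) + ([Q]/Kp1)) (0.270 mM, 10.0 mM, k = 590 /M/s)
    D → Z (k = 1.00 × 10⁻⁴ /s)
    D + G ⇌ X, settled at all times (K = 4.40 × 10⁵ /M)
    D + Q → D + J (k = 2.50 /M/s)

In blue, the half-life of D by its loss to Z is 1.9 h at the end, shorter than the 4.0 h run, and the fading time of 1.59 h puts 70.6% of the L used by the end before 2.00 h, where the making of Q has 62% of its turnover up to the end behind it. In violet, L stands at 34.0% after 2.00 h and 4.69% after 4.00 h, so 69.2% of the L used by the end went in the first half, against the 70.6% of the fading time.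

The readings are simulated from invented constants, and the scatter is random.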